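Slowness, if the isomer of the product has any in its appearance, hides before the first noon reading at 0.833 min, since from there on the isomer-to-target ratio stays flat within scatter in both runs.

all flasks: substrate 0.30 M; second catalyst 0.60 mM
- noon: reagent 0.33 M; free catalyst 45 mM; the very flask that is asked about, followed so far
- midnight: reagent 0.33 M; free catalyst 30 mM; run made earlier
- flask: reagent 0.330 M; free catalyst 45 mM; time 80 min

| run | time / min | isomer of the product / % | target / % |
|---|---|---|---|
| noon | 0.833 | 15.7 | 43.4 |
| noon | 2.50 | 22.9 | 64.1 |
| noon | 4.00 | 24.5 | 69.3 |
| noon | 6.00 | 25.5 | 71.3 |
| noon | 10.0 | 25.8 | 72.7 |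
| midnight | 5.00 | 24.8 | 69.8 |
| midnight | 15.0 | 26.3 | 73.2 |
| midnight | 25.0 | 26.2 | 73.5 |
| midnight | 40.0 | 26.3 | 73.9 |
| midnight | 60.0 | 27.0 | 73.5 |

(scatter of a reading: 0.3 percentage points)

- ratio of isomer of the product to target at 4.0 s
- ratio of isomer of the product to target at 80 min

**Plateau share.** At 40.0 min the midnight run reads isomer as 26.2% of isomer plus target. This plateau share, f, is a reading and carries its scatter.

**Two extremes.** If isomer is born beside target, with one fixed selectivity factor, the ratio at 4.0 s is already the plateau ratio 0.355. If isomer instead comes from target by a reversible exchange of relaxation rate λ, then d[isomer]/dt = λ(f([target] + [isomer]) − [isomer]). For a steady inflow of target from time zero this integrates to a share f(1 − (1 − e^−x)/x), with x = λt, which goes to zero with x.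

**Between them.** The first noon reading shows no shortfall of share, which on this reckoning, allowing for scatter, asks for x of at least 20 there. The time 4.0 s lies earlier than any reading, and x shrinks with it to 1.60, giving a ratio of 0.152. That low end leans on the steady inflow, an assumption of this reckoning. This reckoning therefore places the flask between that value and the plateau ratio at 4.0 s, and on the plateau at 80 min.

**The forecast.** It gave 0.358 (0.335 to 0.38) and 0.367 (0.35 to 0.45), on the ground: “The two products therefore form in parallel at a fixed selectivity”.

**The result.** The flask gives 0.209 at 4.0 s and 0.360 at 80 min.

    substrate + free catalyst → free catalyst + intermediate (k = 2.60 /M/s)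
    reagent + second catalyst + intermediate → second catalyst + target (k = 210 /M²/s)
    target + free catalyst ⇌ isomer of the product + free catalyst, rate k3*[free catalyst]*[target] forward; the back reaction follows from the equilibrium constant (K = 0.360, k = 5.80 /M/s)
    substrate ⇌ dormant form (K = 0.800, k = 0.550 /s)

**Exchange clock.** At the asked late time target and isomer relax by the exchange step alone with a half-life of 0.703 s, far shorter than the time the flask runs. Carried back to the early time, that half-life gives x = 3.94, and the steady-inflow share with f gives a ratio of 0.246, higher than the early ratio of the flask. With 0.011 M of free catalyst, x scales to 0.964 and the same share gives 0.104, while at that early time that neighbour flask stands at 0.0782.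

(Readings and results are simulated with constants of no real substance; noise was put on by code.)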